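The runs come from a simulation for substances that don't exist, and the scatter is random.

The trap in these two runs is to compare them in percent: violet's highest reading, 7.8%, looks lower than teal's 13.7%, but each percentage is taken of a different charge of starting material.

| setting | teal | violet | flask |
|---|---|---|---|
| starting material | 0.10 M | 0.15 M | 0.10 M |
| reagent | 0.105 M | 0.105 M | 0.105 M |
| second substrate | 0.50 M | 0.50 M | 0.500 M |
| third substrate | 0.10 M | 0.10 M | 0.100 M |
| remark | the very flask that is asked about, followed so far | run made earlier |  |
| time |  |  | 15 d |

| run | time / d | target / % |
|---|---|---|
| teal | 0.104 | 9.5 |
| teal | 0.167 | 10.6 |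
| teal | 0.333 | 11.8 |
| teal | 0.500 | 13.7 |
| teal | 1.04 | 10.7 |
| teal | 1.67 | 8.0 |
| teal | 3.00 | 7.6 |
| violet | 0.167 | 7.1 |
| violet | 0.333 | 7.8 |
| violet | 0.625 | 4.0 |
| violet | 1.67 | 3.3 |
| violet | 3.00 | 1.9 |
| violet | 8.00 | 1.8 |
| violet | 15.0 | 0 |

(readings scatter by 1 percentage point)

1. the best time, 15 d at the latest, for target
2. the amount of target, in percent of the starting material charged, at that time
3. the first time at which target reaches 6.3%, in the same percent, in d



So reckon in concentration. Teal's highest reading is 0.0137 M of target and violet's is 0.0117 M, lower even though violet was charged with 1.50 times the starting material of teal, so these highest readings do not rise with that charge. Both runs held 0.105 M of reagent, and I assume that the highest target concentration goes in proportion to the reagent charged, an assumption that these two runs cannot test. Dividing the highest reading by the reagent charged, teal gives 0.130. But the flask asked about repeats teal, so this merely hands back one reading that scatters by 1 percentage point, and that is the weak link. Violet gives 0.111, so I reforge the link as the mean of the two, φ = 0.121, the peak yield on reagent. For the flask, φ times its reagent over its starting material gives a best of 12.7%.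

The forecast gives 12.8% at 0.42 d, slightly above my figure, and the asked level first reached at 0.06 d. On the timing of the maximum it says: “Nothing in either run suggests a late second rise”.

The flask gives 12.5% at 0.399 d and first reaches the level at 0.0692 d, later than the forecast.

second substrate + reagent → second product (k = 0.0123 M⁻¹ h⁻¹); starting material + target → side product (k = 2.46 M⁻¹ h⁻¹); starting material + reagent → target (k = 0.492 M⁻¹ h⁻¹); third substrate ⇌ dormant form (K = 7.20, k = 0.628 h⁻¹); third substrate + reagent → third product (k = 0.454 M⁻¹ h⁻¹) At the best time 59.7% of the charged reagent is still there, and target over that reagent stands at 0.200, beside 0.200 for the rate constant of starting material + reagent over that of starting material + target, a selectivity factor. The flask's own best, divided as before, gives φ = 0.119. In the neighbour flask, charged like the flask but with 0.18 M of reagent, the φ read from the runs gives a best of 21.8%, and the computed best there is 21.3%.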